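Ring C of flavone unit 1 is disconnected at C3–C4 and O1–C8a. In ring A the oxygen-bearing carbons C5, C7 and C8a sit ortho or para to C4a, which carries the C4 carbonyl, so all three C–O bonds can arise from C–F bonds of a symmetric 2,4,6-trifluorobenzoyl group. In one operation the enolate of a ring B acetophenone, which already carries tribenzylated apigenin (rings D, E, F) at C3', is aroylated at carbon and the resulting diketonate oxygen expels an ortho fluoride, closing ring C. The precursor is a Suzuki-derived 3-aryl-4,5-dimethoxyacetophenone; benzyloxide exchange of the remaining C5 and C7 fluorides and global debenzylation finish the synthesis.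

Key step: step 7

Assumption: the C3'–C8'' biaryl axis is treated as configurationally undefined, as in the target SMILES, so the route has no stereochemical element to control.

Step 1
Reactants: 1 apigenin
Product: 2 5,7-bis(benzyloxy)-2-[4-(benzyloxy)phenyl]-4H-chromen-4-one (tri-O-benzylapigenin)
Conditions: BnBr (4 equiv), K2CO3, DMF, 80 °C
Reagents that add atoms: benzyl bromide, BrCc1ccccc1
Why: Williamson etherification (SN2 of the phenoxides on benzyl bromide) should alkylate all three oxygens, the excess reagent and heat being needed only for the hydrogen-bonded 5''-OH.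

Step 2
Reactants: 2 tri-O-benzylapigenin
Product: 3 5,7-bis(benzyloxy)-2-[4-(benzyloxy)phenyl]-8-iodo-4H-chromen-4-one
Conditions: I2, AgO2CCF3, CH2Cl2, 0 °C → rt
Reagents that add atoms: iodine, II
Why: Electrophilic aromatic iodination by trifluoroacetyl hypoiodite formed in the flask should hit ring D, the most electron-rich arene, at C8'', the site known to react in 5,7-dioxygenated flavones whose 5-oxygen is alkylated.

Step 3
Reactants: 4 acetovanillone
Product: 5 1-(4-hydroxy-3-iodo-5-methoxyphenyl)ethanone (5-iodoacetovanillone)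
Conditions: NIS, TsOH·H2O (cat.), MeCN, rt
Reagents that add atoms: N-iodosuccinimide, O=C1CCC(=O)N1I
Why: Electrophilic aromatic iodination of a phenol should go to the only free position ortho to the hydroxyl group, the para position being blocked by the acetyl group.

Step 4
Reactants: 5 5-iodoacetovanillone
Product: 6 1-(3-iodo-4,5-dimethoxyphenyl)ethanone
Conditions: MeI, K2CO3, DMF, rt
Reagents that add atoms: iodomethane, CI
Why: Williamson O-methylation of the phenoxide is routine for this hindered but acidic phenol and leaves the methyl ketone untouched under carbonate.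

Step 5
Reactants: 6 1-(3-iodo-4,5-dimethoxyphenyl)ethanone
Product: 7 1-[3,4-dimethoxy-5-(4,4,5,5-tetramethyl-1,3,2-dioxaborolan-2-yl)phenyl]ethanone
Conditions: B2pin2, PdCl2(dppf) (cat.), KOAc, 1,4-dioxane, 90 °C
Reagents that add atoms: bis(pinacolato)diboron, CC1(C)OB(OC1(C)C)B1OC(C)(C)C(C)(C)O1
Why: Miyaura borylation of an acetyl-activated aryl iodide should be fast, and KOAc is too weak a base to enolise the ketone or to trigger coupling of the product with unreacted iodide.

Step 6
Reactants: 3 8-iodo-tri-O-benzylapigenin; 7 acetophenone pinacol boronate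
Product: 8 8-(5-acetyl-2,3-dimethoxyphenyl)-5,7-bis(benzyloxy)-2-[4-(benzyloxy)phenyl]-4H-chromen-4-one (ring B methyl ketone)
Conditions: Pd(OAc)2 (cat.), SPhos, K3PO4, toluene–H2O, 90 °C
Reagents that add atoms: none
Why: Suzuki–Miyaura coupling with the bulky, electron-rich SPhos ligand on zerovalent palladium should allow oxidative addition into the hindered C8''–I bond and formation of the tri-ortho-substituted C3'–C8'' biaryl, while aqueous K3PO4 leaves the methyl ketone alone.

Step 7
Reactants: 8 ring B methyl ketone; 9 2,4,6-trifluorobenzoyl chloride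
Product: 11 5,7-difluoroflavone unit 1 carrying tribenzylated apigenin at C3', via trifluorophenyl 1,3-diketone 10 (not isolated)
Conditions: LiN(SiMe3)2 (2.1 equiv), THF, −78 °C; 9 (1.05 equiv), −78 → 0 °C; then K2CO3, DMF, 60 °C
Reagents that add atoms: none
Why: LiN(SiMe3)2 turns the acetyl group of 8 into its lithium enolate, whose carbon attacks the acyl chloride of 9 to make C3–C4, and the second equivalent of base deprotonates diketone 10 at once, which pulls the acylation toward the C-aroyl product. In warm DMF the enolate oxygen on C2 adds to C8a, an ortho C–F carbon activated by the C4 carbonyl and by the two other fluorines, and loss of fluoride from the Meisenheimer adduct makes O1–C8a. The closest known reaction type is the one-pot aroylation of ketone enolates with 2-fluorobenzoyl chlorides followed by intramolecular SNAr, a standard entry to flavones and 4-quinolones. Ring C closes by 6-endo-trig addition–elimination at an sp2 carbon (the C4a=C8a bond that relays the charge to the carbonyl lies inside the new ring), helped by the planar chelated Z-enolate. No stereocentre is formed. The step needs C- over O-aroylation, secured by the tightly bound lithium enolate in THF and the excess base, and ortho- over para-fluoride displacement, secured because only the two symmetry-equivalent ortho carbons are within reach of the enolate oxygen; unit 2 has no proton that this base removes and ring A needs no protecting group.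

Step 8
Reactants: 11 5,7-difluoroflavone tribenzyl ether
Product: 12 5,7-bis(benzyloxy)-8-{5-[5,7-bis(benzyloxy)-4-oxo-4H-chromen-2-yl]-2,3-dimethoxyphenyl}-2-[4-(benzyloxy)phenyl]-4H-chromen-4-one (pentabenzyl ether)
Conditions: BnOH (3 equiv), NaH (3 equiv), THF, 0 °C → rt; then 11 in DMF, 0 → 50 °C
Reagents that add atoms: benzyl alcohol, OCc1ccccc1
Why: Twofold SNAr (addition–elimination) should replace the C7 fluoride para and the C5 fluoride ortho to the C4 carbonyl, and benzyloxide is chosen because any alkoxide exchange at the benzylated C5''/C7'' positions is then degenerate and the new ethers match the protecting groups of unit 2.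

Step 9
Reactants: 12 pentabenzyl ether
Product: 13 5'-methoxybilobetin
Conditions: BCl3 (12 equiv), C6HMe5 (15 equiv), CH2Cl2, −78 °C; then MeOH–H2O
Reagents that add atoms: none
Why: Lewis acid cleavage of aryl benzyl ethers with pentamethylbenzene as a Friedel–Crafts trap for the benzyl cation should remove all five benzyl groups at −78 °C, where the C4' and C5' methyl ethers (not ortho to a carbonyl) and both flavone C2=C3 bonds are expected to survive.

Compound list
1 | apigenin, 5,7-dihydroxy-2-(4-hydroxyphenyl)-4H-chromen-4-one | O=c1cc(-c2ccc(O)cc2)oc2cc(O)cc(O)c12 | starting material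
2 | 5,7-bis(benzyloxy)-2-[4-(benzyloxy)phenyl]-4H-chromen-4-one | O=c1cc(-c2ccc(OCc3ccccc3)cc2)oc2cc(OCc3ccccc3)cc(OCc3ccccc3)c12 | intermediate
3 | 5,7-bis(benzyloxy)-2-[4-(benzyloxy)phenyl]-8-iodo-4H-chromen-4-one | O=c1cc(-c2ccc(OCc3ccccc3)cc2)oc2c(I)c(OCc3ccccc3)cc(OCc3ccccc3)c12 | intermediate
4 | acetovanillone, 1-(4-hydroxy-3-methoxyphenyl)ethanone | CC(=O)c1ccc(O)c(OC)c1 | starting material
5 | 1-(4-hydroxy-3-iodo-5-methoxyphenyl)ethanone | CC(=O)c1cc(I)c(O)c(OC)c1 | intermediate
6 | 1-(3-iodo-4,5-dimethoxyphenyl)ethanone | CC(=O)c1cc(I)c(OC)c(OC)c1 | intermediate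
7 | 1-[3,4-dimethoxy-5-(4,4,5,5-tetramethyl-1,3,2-dioxaborolan-2-yl)phenyl]ethanone | CC(=O)c1cc(OC)c(OC)c(B2OC(C)(C)C(C)(C)O2)c1 | intermediate
8 | 8-(5-acetyl-2,3-dimethoxyphenyl)-5,7-bis(benzyloxy)-2-[4-(benzyloxy)phenyl]-4H-chromen-4-one | CC(=O)c1cc(OC)c(OC)c(-c2c(OCc3ccccc3)cc(OCc3ccccc3)c3c(=O)cc(-c4ccc(OCc5ccccc5)cc4)oc23)c1 | intermediate
9 | 2,4,6-trifluorobenzoyl chloride | O=C(Cl)c1c(F)cc(F)cc1F | starting material
10 | 1-{3-[5,7-bis(benzyloxy)-2-(4-benzyloxyphenyl)-4-oxo-4H-chromen-8-yl]-4,5-dimethoxyphenyl}-3-(2,4,6-trifluorophenyl)propane-1,3-dione (present in the flask as its enolate) | O=C(CC(=O)c1c(F)cc(F)cc1F)c1cc(OC)c(OC)c(-c2c(OCc3ccccc3)cc(OCc3ccccc3)c3c(=O)cc(-c4ccc(OCc5ccccc5)cc4)oc23)c1 | intermediate (not isolated)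
11 | 5,7-bis(benzyloxy)-2-[4-(benzyloxy)phenyl]-8-[5-(5,7-difluoro-4-oxo-4H-chromen-2-yl)-2,3-dimethoxyphenyl]-4H-chromen-4-one | COc1cc(-c2cc(=O)c3c(F)cc(F)cc3o2)cc(-c2c(OCc3ccccc3)cc(OCc3ccccc3)c3c(=O)cc(-c4ccc(OCc5ccccc5)cc4)oc23)c1OC | intermediate
12 | 5,7-bis(benzyloxy)-8-{5-[5,7-bis(benzyloxy)-4-oxo-4H-chromen-2-yl]-2,3-dimethoxyphenyl}-2-[4-(benzyloxy)phenyl]-4H-chromen-4-one | COc1cc(-c2cc(=O)c3c(OCc4ccccc4)cc(OCc4ccccc4)cc3o2)cc(-c2c(OCc3ccccc3)cc(OCc3ccccc3)c3c(=O)cc(-c4ccc(OCc5ccccc5)cc4)oc23)c1OC | intermediate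
13 | 5'-methoxybilobetin | COc1cc(-c2cc(=O)c3c(O)cc(O)cc3o2)cc(-c2c(O)cc(O)c3c(=O)cc(-c4ccc(O)cc4)oc23)c1OC | target

Total step count: 9.
Longest linear sequence: 7 steps (4 → 5 → 6 → 7 → 8 → 11 → 12 → 13); the apigenin branch (steps 1 and 2) joins at step 6.

Steps most likely to fail

Step 7. The enolate may be aroylated at oxygen, the acid chloride may be consumed by the amide base, or the diketonate may be acylated a second time, so that ring closure starts from too little diketone. The fallback sets out from 8 and comes back at 11. The lithium enolate of 8 (LiN(SiMe3)2, THF, −78 °C) would be added to commercial 2,4,6-trifluorobenzaldehyde in an aldol addition, in which only a C–C bond can form. This should give the racemic β-hydroxy ketone 1-{3-[5,7-bis(benzyloxy)-2-(4-benzyloxyphenyl)-4-oxo-4H-chromen-8-yl]-4,5-dimethoxyphenyl}-3-hydroxy-3-(2,4,6-trifluorophenyl)propan-1-one F1. Dess–Martin periodinane (CH2Cl2, NaHCO3) would oxidise it to diketone 10, which is then isolated and closed with K2CO3 in DMF to 11.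

Step 8. The exchange may stall after the first fluoride has been replaced, because the new benzyloxy group deactivates ring A, or benzyloxide may add at C2 and open ring C. The fallback sets out from 3 and comes back at 12, building ring C with the ring A oxygens already in place. Commercial 3-iodo-4,5-dimethoxybenzaldehyde would be borylated (B2pin2, PdCl2(dppf), KOAc, dioxane, 90 °C) to 3,4-dimethoxy-5-(4,4,5,5-tetramethyl-1,3,2-dioxaborolan-2-yl)benzaldehyde F2. Suzuki–Miyaura coupling with 3 under the conditions of step 6 should give 3-[5,7-bis(benzyloxy)-2-(4-benzyloxyphenyl)-4-oxo-4H-chromen-8-yl]-4,5-dimethoxybenzaldehyde F3. Claisen–Schmidt condensation with commercial 1-[2,4-bis(benzyloxy)-6-hydroxyphenyl]ethanone (KOH, EtOH–THF, rt) should give the (E)-2'-hydroxychalcone 1-[2,4-bis(benzyloxy)-6-hydroxyphenyl]-3-{3-[5,7-bis(benzyloxy)-2-(4-benzyloxyphenyl)-4-oxo-4H-chromen-8-yl]-4,5-dimethoxyphenyl}prop-2-en-1-one F4. Oxidative cyclisation with catalytic I2 in DMSO at 120 °C then closes ring C to give 12.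

Step 6. Oxidative addition into the di-ortho-substituted, electron-rich C8''–I bond may be slow, so that protodeboronation of 7 or hydrodeiodination of 3 outruns the coupling. The fallback sets out from 3 and comes back at 8 with the roles of the partners exchanged. Palladium-catalysed borylation of 3 with pinacolborane (HBpin, PdCl2(CH3CN)2, SPhos, NEt3, dioxane, 80 °C) would give 5,7-bis(benzyloxy)-2-[4-(benzyloxy)phenyl]-8-(4,4,5,5-tetramethyl-1,3,2-dioxaborolan-2-yl)-4H-chromen-4-one F5. This is coupled with the electron-poor iodide 6 (Pd(OAc)2, SPhos, K3PO4, toluene–H2O, 90 °C), where oxidative addition is easy, to give 8.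

Further compounds
F1 | step 7 | 1-{3-[5,7-bis(benzyloxy)-2-(4-benzyloxyphenyl)-4-oxo-4H-chromen-8-yl]-4,5-dimethoxyphenyl}-3-hydroxy-3-(2,4,6-trifluorophenyl)propan-1-one (racemic) | O=C(CC(O)c1c(F)cc(F)cc1F)c1cc(OC)c(OC)c(-c2c(OCc3ccccc3)cc(OCc3ccccc3)c3c(=O)cc(-c4ccc(OCc5ccccc5)cc4)oc23)c1
F2 | step 8 | 3,4-dimethoxy-5-(4,4,5,5-tetramethyl-1,3,2-dioxaborolan-2-yl)benzaldehyde | COc1cc(C=O)cc(B2OC(C)(C)C(C)(C)O2)c1OC
F3 | step 8 | 3-[5,7-bis(benzyloxy)-2-(4-benzyloxyphenyl)-4-oxo-4H-chromen-8-yl]-4,5-dimethoxybenzaldehyde | COc1cc(C=O)cc(-c2c(OCc3ccccc3)cc(OCc3ccccc3)c3c(=O)cc(-c4ccc(OCc5ccccc5)cc4)oc23)c1OC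
F4 | step 8 | (E)-1-[2,4-bis(benzyloxy)-6-hydroxyphenyl]-3-{3-[5,7-bis(benzyloxy)-2-(4-benzyloxyphenyl)-4-oxo-4H-chromen-8-yl]-4,5-dimethoxyphenyl}prop-2-en-1-one | O=C(/C=C/c1cc(OC)c(OC)c(-c2c(OCc3ccccc3)cc(OCc3ccccc3)c3c(=O)cc(-c4ccc(OCc5ccccc5)cc4)oc23)c1)c1c(O)cc(OCc2ccccc2)cc1OCc1ccccc1
F5 | step 6 | 5,7-bis(benzyloxy)-2-[4-(benzyloxy)phenyl]-8-(4,4,5,5-tetramethyl-1,3,2-dioxaborolan-2-yl)-4H-chromen-4-one | O=c1cc(-c2ccc(OCc3ccccc3)cc2)oc2c(B3OC(C)(C)C(C)(C)O3)c(OCc3ccccc3)cc(OCc3ccccc3)c12
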